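The runs were computed from invented constants; the scatter is artificial.

The violet charge of solid substrate is 4.17 times the blue one, yet at 8.00 min blue holds 0.147 M of dissolved starting material and violet 0.140 M.

in all of them: reagent 1.46 M; free catalyst 150 mM
- blue: solid substrate 0.36 M; second substrate 0.73 M; run made earlier
- violet: solid substrate 1.5 M; second substrate 0.73 M; run made earlier
- flask: solid substrate 0.73 M; second substrate 0.730 M; time 12 min

- blue (time / min: target / %, starting material / %, solid substrate / %): 1.00: 0.6, 6.0, 93.1; 2.00: 0.1, 12.8, 86.9; 3.00: 1.2, 17.9, 80.2; 4.00: 0.8, 25.1, 75.5; 5.00: 0.7, 28.9, 69.3; 6.00: 1.9, 35.1, 65.6; 8.00: 3.2, 40.8, 56.8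
- violet (time / min: target / %, starting material / %, solid substrate / %): 1.00: 0.8, 1.0, 99.1; 2.00: 0, 4.0, 97.1; 3.00: 0, 5.4, 93.8; 4.00: 0, 8.1, 94.0; 5.00: 0.7, 7.2, 91.8; 6.00: 1.5, 8.6, 91.6; 8.00: 0, 9.3, 88.9

(each reading ± 1 percentage point)

- solid substrate is a solid; its amount is given per volume of the solution
- at the start none of the solid substrate is in solution
- starting material is what solid substrate becomes in solution
- starting material means what is dissolved; the solid is not counted in it

- how much target there is at 12 min, in percent of the solid substrate charged
- concentration of starting material in solution at 12 min, in percent of saturation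

The readings give a ledger of the solid substrate charged in three entries: solid, starting material, target. At 8.00 min the blue entries sum to 101% and the violet ones to 98.2%, with a scatter of 1 percentage point on each entry. The dissolved entry is the one to carry from run to run, in molar and not in percent. The log position is the share of the way from the blue charge to the violet charge, counted in powers of ten; for the flask it is 0.495. The flask's dissolved concentration is then the blue one times the violet-to-blue ratio raised to the log position. This reckoning, which is not the forecast's, books 0.143 M in the flask at 8.00 min, or 19.6% of its charge, and it stops at the last reading. The forecast goes on to the asked time: target 3% (1.8% to 5%) and 72% of saturation (58% to 85%), with dissolution “limited by approach to saturation”.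

The flask gives 6.52% of target and stands at 51.3% of saturation, under this scheme:

    starting material + free catalyst ⇌ catalyst intermediate A (K = 2.20 M⁻¹, k = 2.90 M⁻¹ min⁻¹)
    second substrate + free catalyst ⇌ catalyst intermediate B (K = 230 M⁻¹, k = 110 M⁻¹ min⁻¹)
    reagent + catalyst intermediate B → free catalyst + second product (k = 0.340 M⁻¹ min⁻¹)
    second substrate → decomposition product (k = 7.10 × 10⁻⁴ min⁻¹)
    solid substrate ⇌ starting material, rate k5*(cs5 - [starting material]) while solid is left; crystals form when [starting material] > cs5 (solubility = 0.310 M, k = 0.0870 min⁻¹)
    reagent + catalyst intermediate A → free catalyst + target (k = 11.0 M⁻¹ min⁻¹)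

At 6.00 min catalyst intermediate B, the resting state, holds 96.4% of the catalyst charged, while target stands at 0.535%. The log position applied to the readings at that time books 17.5% of the flask's charge as starting material, and the flask holds 16.8%. Applied to the readings at 3.00 min, it books 9.89% for the same flask read at that time, which holds 9.65%.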